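**Retrosynthetic overview**
1. The C8 side chain comes off last: E-selective Horner–Wadsworth–Emmons olefination on a C8 phosphonopropionate ester, then removal of both silyl ethers.
2. The ten-membered ring is formed second, by ring-closing metathesis at C1=C10 (ring-cis trisubstituted alkene).
3. C7–C8 is made by a zinc Barbier addition of a 3-(bromomethyl)butenolide to 3-methylbut-3-enal, which sets C7 and C8 from C6; C11 follows by conjugate reduction in the macrocycle.
4. The lactone ring is formed first, as a butenolide by ring-closing metathesis of a bis-allylic 2-(bromomethyl)acrylate. Its C6–O bond is the key bond: an enantioselective allylic C–H acyloxylation of a 1,4-diene sets C6, the only reagent-controlled stereocentre.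
5. The 1,4-diene with the Z C4=C5 alkene comes from propargyl alcohol by copper-catalysed carbomagnesiation and allylation.

Assumption: CNP0222998.2 is taken to be exactly the structure of the given SMILES; atoms are referred to by germacrane numbering (C6 lactone carbinol, C7 ring fusion, C8 ester carbinol, C11 lactone α-carbon, C15 hydroxymethyl carbon).

**Route**

Step 1
Reactants: 1 prop-2-yn-1-ol; 2 but-3-en-1-ylmagnesium bromide; 3 allyl bromide
Product: 5 (2Z)-2-(but-3-en-1-yl)hexa-2,5-dien-1-ol, via cyclic alkenylmagnesium alkoxide 4 (not isolated)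
Conditions: 2 (2.6 equiv), CuI (10 mol %), Et2O–THF, 0 °C → rt; then 3 (3 equiv), 0 °C → rt; aq NH4Cl
Reagents that add atoms: none
Why: Copper-catalysed anti-carbomagnesiation of the propargylic alkoxide puts the butenyl group on the internal carbon and gives a five-membered alkenylmagnesium chelate, so the allyl group that replaces magnesium ends up cis to CH2OH and the Z C4=C5 alkene is fixed here.

Step 2
Reactants: 5 (2Z)-2-(but-3-en-1-yl)hexa-2,5-dien-1-ol
Product: 6 tert-butyl{[(2Z)-2-(but-3-en-1-yl)hexa-2,5-dien-1-yl]oxy}dimethylsilane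
Conditions: TBSCl, imidazole, CH2Cl2, 0 °C → rt
Reagents that add atoms: tert-butyldimethylsilyl chloride, CC(C)(C)[Si](C)(C)Cl
Why: Standard silylation of the primary allylic alcohol, which would otherwise attack the allyl intermediate of step 3 and compete in the later acylation.

Step 3
Reactants: 6 tert-butyl{[(2Z)-2-(but-3-en-1-yl)hexa-2,5-dien-1-yl]oxy}dimethylsilane; 7 2-(bromomethyl)prop-2-enoic acid
Product: 8 (3S,4Z)-5-({[tert-butyl(dimethyl)silyl]oxy}methyl)nona-1,4,8-trien-3-yl 2-(bromomethyl)prop-2-enoate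
Conditions: Pd(OAc)2 (10 mol %), chiral aryl sulfoxide–oxazoline ligand (12 mol %), 7 (3 equiv), 2,6-dimethyl-1,4-benzoquinone (1.5 equiv), iPr2NEt (0.3 equiv), CH2Cl2–1,4-dioxane, 40 °C
Reagents that add atoms: none
Why: Proposed new method: the divalent palladium catalyst binds the terminal vinyl group of 6 and removes a hydrogen from the doubly allylic CH2 (the most acidic C–H, so the mono-allylic CH2 of the butenyl chain should react much more slowly) to give a 1-alkenyl-π-allylpalladium carboxylate; quinone-promoted inner-sphere C–O reductive elimination at the internal allyl terminus, inside the chiral pocket of the sulfoxide–oxazoline ligand (enantiomer chosen for the S ester), forms the C6–O bond and sets C6, and the zerovalent palladium is reoxidised by the quinone; the closest known reactions are the branched-selective allylic C–H esterification of terminal alkenes with Pd(OAc)2, a bis-sulfoxide and benzoquinone (racemic), the enantioselective intramolecular allylic C–H oxidation with palladium sulfoxide–oxazoline catalysts and the enantioselective palladium-catalysed allylic C–H alkylation of 1,4-dienes, whereas an intermolecular enantioselective acyloxylation of a 1,4-diene at its doubly allylic carbon is not known.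

Step 4
Reactants: 8 (3S,4Z)-5-({[tert-butyl(dimethyl)silyl]oxy}methyl)nona-1,4,8-trien-3-yl 2-(bromomethyl)prop-2-enoate
Product: 9 (5R)-3-(bromomethyl)-5-[(1Z)-2-({[tert-butyl(dimethyl)silyl]oxy}methyl)hexa-1,5-dien-1-yl]furan-2(5H)-one
Conditions: second-generation Hoveyda–Grubbs catalyst (H2IMes)Cl2Ru=CH(2-iPrOC6H4) (5 mol %), toluene (3 mM), 60 °C
Reagents that add atoms: none
Why: Ring-closing metathesis of the vinyl group onto the acrylate gives the butenolide and ethene; the butenyl chain is trans to the carbinol carbon across the Z alkene, so no seven-membered ring can form, and the stereocentre is untouched (the descriptor changes to R only through the priority rules).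

Step 5
Reactants: 10 3-methylbut-3-en-1-ol
Product: 11 3-methylbut-3-enal
Conditions: Dess–Martin periodinane, CH2Cl2, 0 °C → rt; solution used at once
Reagents that add atoms: none
Why: Dess–Martin oxidation of the homoallylic alcohol under non-basic conditions gives the β,γ-unsaturated aldehyde, which is used cold and immediately to avoid isomerisation to the conjugated enal.

Step 6
Reactants: 9 (5R)-3-(bromomethyl)-5-[(1Z)-2-({[tert-butyl(dimethyl)silyl]oxy}methyl)hexa-1,5-dien-1-yl]furan-2(5H)-one; 11 3-methylbut-3-enal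
Product: 13 (4R,5R)-5-[(1Z)-2-({[tert-butyl(dimethyl)silyl]oxy}methyl)hexa-1,5-dien-1-yl]-4-[(1S)-1-hydroxy-3-methylbut-3-en-1-yl]-3-methylideneoxolan-2-one, via butenolide allylzinc bromide 12 (not isolated)
Conditions: 11 (2 equiv), Zn dust, THF–sat. aq NH4Cl, 0 °C → rt
Reagents that add atoms: none
Why: Zinc-mediated Barbier allylation in which the allylzinc reacts at its ring carbon (C7) through a six-membered chair transition state, anti to the C6 side chain and with the ring-locked allyl geometry (C6 trans to CH2Zn) giving the adduct with the C8 hydroxyl anti to the C7–C6 bond, so C7 (R) and C8 (S) are both set from C6 and the α-methylene lactone is formed.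

Step 7
Reactants: 13 (4R,5R)-5-[(1Z)-2-({[tert-butyl(dimethyl)silyl]oxy}methyl)hexa-1,5-dien-1-yl]-4-[(1S)-1-hydroxy-3-methylbut-3-en-1-yl]-3-methylideneoxolan-2-one
Product: 14 (3aR,4S,6Z,10Z,11aR)-10-({[tert-butyl(dimethyl)silyl]oxy}methyl)-4-hydroxy-6-methyl-3-methylidene-3a,4,5,8,9,11a-hexahydrocyclodeca[b]furan-2(3H)-one
Conditions: second-generation Grubbs catalyst (H2IMes)(PCy3)Cl2Ru=CHPh (2 × 7.5 mol %), 1,4-benzoquinone (20 mol %), toluene (1 mM), 80 °C
Reagents that add atoms: none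
Why: Ring-closing metathesis between the monosubstituted and the 1,1-disubstituted alkene at high dilution; the ten-membered ring, which already holds the ring-trans C4=C5 alkene and the trans lactone, is expected to close to the ring-cis (Z) C1=C10 alkene, and closure onto the lactone methylene would require an impossible trans alkene in an eight-membered ring.

Step 8
Reactants: 14 (3aR,4S,6Z,10Z,11aR)-10-({[tert-butyl(dimethyl)silyl]oxy}methyl)-4-hydroxy-6-methyl-3-methylidene-3a,4,5,8,9,11a-hexahydrocyclodeca[b]furan-2(3H)-one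
Product: 15 (3S,3aR,4S,6Z,10Z,11aR)-10-({[tert-butyl(dimethyl)silyl]oxy}methyl)-4-hydroxy-3,6-dimethyl-3a,4,5,8,9,11a-hexahydrocyclodeca[b]furan-2(3H)-one
Conditions: NaBH4, MeOH, 0 °C
Reagents that add atoms: none
Why: Conjugate (1,4) hydride reduction of the α-methylene lactone; protonation of the lactone enolate gives the all-trans lactone with 11S (methyl trans to C8), the thermodynamically preferred epimer and the usual outcome for germacranolides.

Step 9
Reactants: 15 (3S,3aR,4S,6Z,10Z,11aR)-10-({[tert-butyl(dimethyl)silyl]oxy}methyl)-4-hydroxy-3,6-dimethyl-3a,4,5,8,9,11a-hexahydrocyclodeca[b]furan-2(3H)-one; 16 2-(diethoxyphosphoryl)propanoic acid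
Product: 17 (3S,3aR,4S,6Z,10Z,11aR)-10-({[tert-butyl(dimethyl)silyl]oxy}methyl)-3,6-dimethyl-2-oxo-2,3,3a,4,5,8,9,11a-octahydrocyclodeca[b]furan-4-yl 2-(diethoxyphosphoryl)propanoate
Conditions: 16, DCC, DMAP (cat.), CH2Cl2, 0 °C → rt
Reagents that add atoms: none
Why: Steglich esterification of the secondary C8 alcohol with retention; the phosphonate carbon is a mixture of epimers that disappears in the next step.

Step 10
Reactants: 17 (3S,3aR,4S,6Z,10Z,11aR)-10-({[tert-butyl(dimethyl)silyl]oxy}methyl)-3,6-dimethyl-2-oxo-2,3,3a,4,5,8,9,11a-octahydrocyclodeca[b]furan-4-yl 2-(diethoxyphosphoryl)propanoate; 18 {[tert-butyl(dimethyl)silyl]oxy}acetaldehyde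
Product: 19 (3S,3aR,4S,6Z,10Z,11aR)-10-({[tert-butyl(dimethyl)silyl]oxy}methyl)-3,6-dimethyl-2-oxo-2,3,3a,4,5,8,9,11a-octahydrocyclodeca[b]furan-4-yl (2E)-4-{[tert-butyl(dimethyl)silyl]oxy}-2-methylbut-2-enoate
Conditions: 18, LiCl, DBU, MeCN, 0 °C → rt
Reagents that add atoms: none
Why: Horner–Wadsworth–Emmons olefination under Masamune–Roush conditions gives the E trisubstituted enoate under base mild enough to leave the lactone and its stereocentres intact.

Step 11
Reactants: 19 (3S,3aR,4S,6Z,10Z,11aR)-10-({[tert-butyl(dimethyl)silyl]oxy}methyl)-3,6-dimethyl-2-oxo-2,3,3a,4,5,8,9,11a-octahydrocyclodeca[b]furan-4-yl (2E)-4-{[tert-butyl(dimethyl)silyl]oxy}-2-methylbut-2-enoate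
Product: 20 (3S,3aR,4S,6Z,10Z,11aR)-10-(hydroxymethyl)-3,6-dimethyl-2-oxo-2,3,3a,4,5,8,9,11a-octahydrocyclodeca[b]furan-4-yl (2E)-4-hydroxy-2-methylbut-2-enoate
Conditions: HF·pyridine, THF–pyridine, 0 °C → rt
Reagents that add atoms: none
Why: Fluoride-mediated global desilylation removes both primary silyl ethers without touching the ester, the lactone or the alkenes.

**Compound list**
1 | prop-2-yn-1-ol | C#CCO | starting material
2 | but-3-en-1-ylmagnesium bromide | C=CCC[Mg]Br | starting material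
3 | allyl bromide (3-bromoprop-1-ene) | C=CCBr | starting material
4 | 4-(but-3-en-1-yl)-2,5-dihydro-1,2-oxamagnesole (cyclic alkenylmagnesium alkoxide) | C=CCCC1=C[Mg]OC1 | intermediate (not isolated)
5 | (2Z)-2-(but-3-en-1-yl)hexa-2,5-dien-1-ol | C=CCC/C(CO)=C/CC=C | intermediate
6 | tert-butyl{[(2Z)-2-(but-3-en-1-yl)hexa-2,5-dien-1-yl]oxy}dimethylsilane | C=CCC/C(CO[Si](C)(C)C(C)(C)C)=C/CC=C | intermediate
7 | 2-(bromomethyl)prop-2-enoic acid | C=C(CBr)C(=O)O | starting material
8 | (3S,4Z)-5-({[tert-butyl(dimethyl)silyl]oxy}methyl)nona-1,4,8-trien-3-yl 2-(bromomethyl)prop-2-enoate | C=CCC/C(CO[Si](C)(C)C(C)(C)C)=C/[C@@H](OC(=O)C(=C)CBr)C=C | intermediate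
9 | (5R)-3-(bromomethyl)-5-[(1Z)-2-({[tert-butyl(dimethyl)silyl]oxy}methyl)hexa-1,5-dien-1-yl]furan-2(5H)-one | C=CCC/C(CO[Si](C)(C)C(C)(C)C)=C/[C@H]1OC(=O)C(CBr)=C1 | intermediate
10 | 3-methylbut-3-en-1-ol | CC(=C)CCO | starting material
11 | 3-methylbut-3-enal | CC(=C)CC=O | intermediate
12 | ({(5R)-5-[(1Z)-2-({[tert-butyl(dimethyl)silyl]oxy}methyl)hexa-1,5-dien-1-yl]-2-oxo-2,5-dihydrofuran-3-yl}methyl)zinc bromide | C=CCC/C(CO[Si](C)(C)C(C)(C)C)=C/[C@H]1OC(=O)C(C[Zn]Br)=C1 | intermediate (not isolated)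
13 | (4R,5R)-5-[(1Z)-2-({[tert-butyl(dimethyl)silyl]oxy}methyl)hexa-1,5-dien-1-yl]-4-[(1S)-1-hydroxy-3-methylbut-3-en-1-yl]-3-methylideneoxolan-2-one | C=CCC/C(CO[Si](C)(C)C(C)(C)C)=C/[C@H]1OC(=O)C(=C)[C@@H]1[C@@H](O)CC(C)=C | intermediate
14 | (3aR,4S,6Z,10Z,11aR)-10-({[tert-butyl(dimethyl)silyl]oxy}methyl)-4-hydroxy-6-methyl-3-methylidene-3a,4,5,8,9,11a-hexahydrocyclodeca[b]furan-2(3H)-one | C/C1=C/CC/C(CO[Si](C)(C)C(C)(C)C)=C/[C@H]2OC(=O)C(=C)[C@@H]2[C@@H](O)C1 | intermediate
15 | (3S,3aR,4S,6Z,10Z,11aR)-10-({[tert-butyl(dimethyl)silyl]oxy}methyl)-4-hydroxy-3,6-dimethyl-3a,4,5,8,9,11a-hexahydrocyclodeca[b]furan-2(3H)-one | C/C1=C/CC/C(CO[Si](C)(C)C(C)(C)C)=C/[C@H]2OC(=O)[C@@H](C)[C@@H]2[C@@H](O)C1 | intermediate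
16 | 2-(diethoxyphosphoryl)propanoic acid | CCOP(=O)(OCC)C(C)C(=O)O | starting material
17 | (3S,3aR,4S,6Z,10Z,11aR)-10-({[tert-butyl(dimethyl)silyl]oxy}methyl)-3,6-dimethyl-2-oxo-2,3,3a,4,5,8,9,11a-octahydrocyclodeca[b]furan-4-yl 2-(diethoxyphosphoryl)propanoate (both epimers at the phosphonate carbon) | C/C1=C/CC/C(CO[Si](C)(C)C(C)(C)C)=C/[C@H]2OC(=O)[C@@H](C)[C@@H]2[C@@H](OC(=O)C(C)P(=O)(OCC)OCC)C1 | intermediate
18 | {[tert-butyl(dimethyl)silyl]oxy}acetaldehyde | CC(C)(C)[Si](C)(C)OCC=O | starting material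
19 | (3S,3aR,4S,6Z,10Z,11aR)-10-({[tert-butyl(dimethyl)silyl]oxy}methyl)-3,6-dimethyl-2-oxo-2,3,3a,4,5,8,9,11a-octahydrocyclodeca[b]furan-4-yl (2E)-4-{[tert-butyl(dimethyl)silyl]oxy}-2-methylbut-2-enoate | C/C1=C/CC/C(CO[Si](C)(C)C(C)(C)C)=C/[C@H]2OC(=O)[C@@H](C)[C@@H]2[C@@H](OC(=O)/C(C)=C/CO[Si](C)(C)C(C)(C)C)C1 | intermediate
20 | (3S,3aR,4S,6Z,10Z,11aR)-10-(hydroxymethyl)-3,6-dimethyl-2-oxo-2,3,3a,4,5,8,9,11a-octahydrocyclodeca[b]furan-4-yl (2E)-4-hydroxy-2-methylbut-2-enoate (CNP0222998.2) | C/C1=C/CC/C(CO)=C/[C@H]2OC(=O)[C@@H](C)[C@@H]2[C@@H](OC(=O)/C(C)=C/CO)C1 | target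

**Step count**
Total: 11 steps. Longest linear sequence: 10 steps (steps 1–4 and 6–11, from prop-2-yn-1-ol); step 5 is a one-step side branch.

**Steps most likely to fail**

Step 3 (the proposed new C–H acyloxylation). The risks are attack at the outer allyl terminus (linear dienyl ester), competing oxidation next to the butenyl alkene, low enantioselectivity, and re-ionisation of the bis-allylic ester. The fallback uses known chemistry only; it sets out from intermediate 4 (made from 1 and 2 as in step 1) and comes back at 8. Intermediate 4 is quenched with I2 instead of allyl bromide to give the vinyl iodide (2Z)-2-(but-3-en-1-yl)-3-iodoprop-2-en-1-ol F1. Silylation (TBSCl, imidazole) gives tert-butyl{[(2Z)-2-(but-3-en-1-yl)-3-iodoprop-2-en-1-yl]oxy}dimethylsilane F2. Iodine–lithium exchange (t-BuLi, Et2O, −78 °C), transmetalation with ZnBr2 and amino-alcohol-catalysed enantioselective alkenylzinc addition to acrolein ((+)-3-exo-morpholinoisoborneol) give the divinyl carbinol (3S,4Z)-5-({[tert-butyl(dimethyl)silyl]oxy}methyl)nona-1,4,8-trien-3-ol F3. Steglich esterification of F3 with acid 7 (N,N′-diisopropylcarbodiimide, cat. DMAP, CH2Cl2, −20 °C) gives 8 with retention. Here C6 is set by C–C bond formation and the C–O bond by plain acylation, at the cost of one extra step.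

Step 7 (ten-membered ring by metathesis). The risks are oligomers, no closure because of transannular strain, or the ring-trans alkene. The fallback sets out from 13 and comes back at 15. The ring is closed on a C8 ketone and the C8 stereocentre is set afterwards inside the ring. Conjugate reduction of 13 (NaBH4, MeOH, 0 °C; DBU to settle C11) gives (3S,4R,5R)-5-[(1Z)-2-({[tert-butyl(dimethyl)silyl]oxy}methyl)hexa-1,5-dien-1-yl]-4-[(1S)-1-hydroxy-3-methylbut-3-en-1-yl]-3-methyloxolan-2-one F7. Dess–Martin oxidation gives the ketone (3S,4S,5R)-5-[(1Z)-2-({[tert-butyl(dimethyl)silyl]oxy}methyl)hexa-1,5-dien-1-yl]-3-methyl-4-(3-methylbut-3-enoyl)oxolan-2-one F8. Metathesis under the conditions of step 7 then gives the macrocyclic ketone (3S,3aS,6Z,10Z,11aR)-10-({[tert-butyl(dimethyl)silyl]oxy}methyl)-3,6-dimethyl-3a,5,8,9-tetrahydrocyclodeca[b]furan-2,4(3H,11aH)-dione F9; the sp2 C8 lowers transannular strain and removes the free hydroxyl that can bind ruthenium. Hydride delivery from the outer face of the ring (NaBH4, CeCl3·7H2O, MeOH, −40 °C) gives 15. The facial selectivity of this reduction is not established; if it gives the C8 epimer, that epimer is F6 and the Mitsunobu inversion described under step 6 takes it to 17.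

Step 6 (Barbier addition). The risks are that the 8-epimer dominates if the reaction leaves the chair transition state, and that 11 isomerises to the conjugated enal. The fallback sets out from 9 and 11 and comes back at 17. If the main adduct is the epimer (4R,5R)-5-[(1Z)-2-({[tert-butyl(dimethyl)silyl]oxy}methyl)hexa-1,5-dien-1-yl]-4-[(1R)-1-hydroxy-3-methylbut-3-en-1-yl]-3-methylideneoxolan-2-one F4, it is carried through the conditions of step 7 to (3aR,4R,6Z,10Z,11aR)-10-({[tert-butyl(dimethyl)silyl]oxy}methyl)-4-hydroxy-6-methyl-3-methylidene-3a,4,5,8,9,11a-hexahydrocyclodeca[b]furan-2(3H)-one F5. The conditions of step 8 then give (3S,3aR,4R,6Z,10Z,11aR)-10-({[tert-butyl(dimethyl)silyl]oxy}methyl)-4-hydroxy-3,6-dimethyl-3a,4,5,8,9,11a-hexahydrocyclodeca[b]furan-2(3H)-one F6. The C8–O ester bond is then formed with inversion by Mitsunobu reaction with acid 16 (PPh3, diisopropyl azodicarboxylate, toluene, 0 °C → rt), which gives 17 directly.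

**Further compounds**
F1 | step 3 | (2Z)-2-(but-3-en-1-yl)-3-iodoprop-2-en-1-ol | C=CCC/C(CO)=C/I
F2 | step 3 | tert-butyl{[(2Z)-2-(but-3-en-1-yl)-3-iodoprop-2-en-1-yl]oxy}dimethylsilane | C=CCC/C(CO[Si](C)(C)C(C)(C)C)=C/I
F3 | step 3 | (3S,4Z)-5-({[tert-butyl(dimethyl)silyl]oxy}methyl)nona-1,4,8-trien-3-ol | C=CCC/C(CO[Si](C)(C)C(C)(C)C)=C/[C@@H](O)C=C
F4 | step 6 | (4R,5R)-5-[(1Z)-2-({[tert-butyl(dimethyl)silyl]oxy}methyl)hexa-1,5-dien-1-yl]-4-[(1R)-1-hydroxy-3-methylbut-3-en-1-yl]-3-methylideneoxolan-2-one | C=CCC/C(CO[Si](C)(C)C(C)(C)C)=C/[C@H]1OC(=O)C(=C)[C@@H]1[C@H](O)CC(C)=C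
F5 | step 6 | (3aR,4R,6Z,10Z,11aR)-10-({[tert-butyl(dimethyl)silyl]oxy}methyl)-4-hydroxy-6-methyl-3-methylidene-3a,4,5,8,9,11a-hexahydrocyclodeca[b]furan-2(3H)-one | C/C1=C/CC/C(CO[Si](C)(C)C(C)(C)C)=C/[C@H]2OC(=O)C(=C)[C@@H]2[C@H](O)C1
F6 | step 6 | (3S,3aR,4R,6Z,10Z,11aR)-10-({[tert-butyl(dimethyl)silyl]oxy}methyl)-4-hydroxy-3,6-dimethyl-3a,4,5,8,9,11a-hexahydrocyclodeca[b]furan-2(3H)-one | C/C1=C/CC/C(CO[Si](C)(C)C(C)(C)C)=C/[C@H]2OC(=O)[C@@H](C)[C@@H]2[C@H](O)C1
F7 | step 7 | (3S,4R,5R)-5-[(1Z)-2-({[tert-butyl(dimethyl)silyl]oxy}methyl)hexa-1,5-dien-1-yl]-4-[(1S)-1-hydroxy-3-methylbut-3-en-1-yl]-3-methyloxolan-2-one | C=CCC/C(CO[Si](C)(C)C(C)(C)C)=C/[C@H]1OC(=O)[C@@H](C)[C@@H]1[C@@H](O)CC(C)=C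
F8 | step 7 | (3S,4S,5R)-5-[(1Z)-2-({[tert-butyl(dimethyl)silyl]oxy}methyl)hexa-1,5-dien-1-yl]-3-methyl-4-(3-methylbut-3-enoyl)oxolan-2-one | C=CCC/C(CO[Si](C)(C)C(C)(C)C)=C/[C@H]1OC(=O)[C@@H](C)[C@@H]1C(=O)CC(C)=C
F9 | step 7 | (3S,3aS,6Z,10Z,11aR)-10-({[tert-butyl(dimethyl)silyl]oxy}methyl)-3,6-dimethyl-3a,5,8,9-tetrahydrocyclodeca[b]furan-2,4(3H,11aH)-dione | C/C1=C/CC/C(CO[Si](C)(C)C(C)(C)C)=C/[C@H]2OC(=O)[C@@H](C)[C@@H]2C(=O)C1
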